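The earlier runs and the new flask were generated by integration on assumed constants, and the scatter is random.

- At late times the west run's target stands still near 36.8%, while its substrate drifts from 13.2% at 2.50 d to 10.0% at 10.0 d. In this reckoning the flask should therefore stop gaining near 2.50 d, then fade slowly.

| setting | west | south | south-west | flask |
|---|---|---|---|---|
| substrate | 0.10 M | 0.10 M | 0.050 M | 0.10 M |
| coupling partner | 0.17 M | 0.26 M | 0.12 M | 0.120 M |
| remark | run made earlier | run made earlier | run made earlier |  |
| time |  |  |  | 15 d |

- west (time / d: target / %, substrate / %): 0.833: 32.1, 21.1; 1.25: 35.0, 17.7; 1.67: 35.9, 14.9; 2.50: 37.1, 13.2; 4.00: 36.4, 12.6; 6.00: 35.8, 11.1; 10.0: 36.8, 10.0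
- south (time / d: target / %, substrate / %): 0.833: 27.6, 3.2; 1.25: 27.0, 1.5; 1.67: 28.7, 1.5; 2.50: 29.1, 1.4; 4.00: 29.9, 1.2; 6.00: 27.2, 0; 10.0: 27.8, 0.2
- south-west (time / d: target / %, substrate / %): 0.833: 35.2, 17.9; 1.67: 40.1, 11.1; 2.50: 41.8, 10.3; 5.00: 43.4, 5.6; 10.0: 44.1, 6.3

(scatter of a reading: 1 percentage point)

- time, not beyond 15 d, at which the flask holds most target
- the amount of target, in percent of the substrate charged, at that time



- The useful quantity is the waste ratio: substrate converted to anything but target, per target, per molar of partner charged, a selectivity factor. It is read in two ways.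
- From last readings it gives 8.50 L mol⁻¹ (west), 9.96 L mol⁻¹ (south) and 9.37 L mol⁻¹ (south-west), so it holds steady as partner changes.
- From first readings it gives 8.58 L mol⁻¹, 9.64 L mol⁻¹ and 11.1 L mol⁻¹. South-west parts from its last reading, but a first reading covers just the start of a run, so the last readings are kept, with mean 9.28 L mol⁻¹.
- At 0.120 M of partner, the flask should turn 47.3% of converted substrate into target.
- A ratio steady in this way suggests a side path taking two partners, so each substrate converted costs at least 1.53 partners. The west run paid 1.89. These costs put the flask's target between 30.1% and 37.2%.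
- The forecast gave 37% at 15 d, “reached by a few days and then flat”.
- The flask holds most target, 35.2%, at 3.31 d.

    substrate + coupling partner → target (k = 1.90 × 10⁻⁴ L mol⁻¹ s⁻¹)
    substrate + 2 coupling partner → side product A (k = 0.00320 L² mol⁻² s⁻¹)
    coupling partner → decomposed reagent (k = 5.40 × 10⁻⁶ s⁻¹)
    substrate + target → side product B (k = 5.20 × 10⁻⁶ L mol⁻¹ s⁻¹)

- Removing the reaction to side product A lifts the flask's highest target from 35.2% to 72.8%. At the best time, the flask's waste ratio is 8.16 L mol⁻¹, close to the carried 9.28 L mol⁻¹. For the neighbour flask with 0.30 M of partner, the carried ratio gives a target share of 26.4%, and that flask ends with 23.8% target and 0.0058% substrate.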